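**Plan**

- Retrosynthesis first cuts the two outer bonds between the free carbons of rings B and D and the CH2 bridges that carry rings A and E (butyrylfilicinic acid units).
- Next, two ring bonds are cut in each of rings B and D: from the inner-bridge-bearing carbon to the hydroxylated carbon lying between it and the butyryl-bearing carbon, and from the butyryl-bearing carbon to its other hydroxylated neighbour.
- The feature that allows this: in rings B and D the butyryl-bearing carbon and the hydroxylated carbon between it and the bridge-bearing carbon are C2 and C1 of a 3-oxohexanoyl unit, and the other four ring carbons (C–CH2, C–OH, C–H, C–OH) are C4 to C1 of an acetoacetate whose C4 already holds the inner bridge.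
- Last, each arm is cut between the benzylic CH2 and the acetoacetate γ-carbon, and ring C is traced back to 1,3,5-trimethoxybenzene (butyrylation, then two chloromethylations).
- Forward: ring C is bought as the arene, rings B and D are closed together in one two-directional operation, and rings A and E are made separately and attached last; the target has no stereocentre, so nothing has to be set or protected against scrambling.

Key step: step 6

Remark: the target is drawn as one enol tautomer; the compound obtained equilibrates among the enol forms of its β-triketone rings (A, E) and phloroglucinol rings (B, C, D).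

Remark: steps 3, 6 and 11 act on both sides of the ring C core at once, so each consumes two molecules of its partner (5, 10 and 17). The Reactants lines give the equivalents consumed, the Conditions lines the amounts charged, and the second molecule is also entered under the reagents that add atoms.

**Route**

Step 1
Reactants: 1 1,3,5-trimethoxybenzene; 2 butyryl chloride
Product: 3 1-(2,4,6-trimethoxyphenyl)butan-1-one
Conditions: AlCl3 (1.1 equiv), CH2Cl2, −10 → 0 °C; cold dilute HCl
Reagents that add atoms: none
Why: Friedel–Crafts acylation of the symmetric, strongly activated arene, whose three free positions are equivalent, should stop at the monoketone because the acyl group deactivates the ring, while low temperature and near-stoichiometric AlCl3 limit cleavage of the ortho methyl ethers.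

Step 2
Reactants: 3 1-(2,4,6-trimethoxyphenyl)butan-1-one
Product: 4 1-[3,5-bis(chloromethyl)-2,4,6-trimethoxyphenyl]butan-1-one
Conditions: paraformaldehyde (5 equiv), HCl gas, ZnCl2 (cat.), AcOH, 50 °C; product used without chromatography
Reagents that add atoms: formaldehyde (as paraformaldehyde), C=O; hydrogen chloride, Cl
Why: Blanc chloromethylation should take place twice because each of the two remaining ring positions is ortho or para to all three methoxy groups and the butyryl group is twisted out of conjugation, and after the second substitution the product has no ring position left for diarylmethane formation.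

Step 3
Reactants: 4 1-[3,5-bis(chloromethyl)-2,4,6-trimethoxyphenyl]butan-1-one; 5 methyl acetoacetate (2 equiv)
Product: 6 dimethyl 5,5'-(5-butanoyl-2,4,6-trimethoxy-1,3-phenylene)bis(3-oxopentanoate)
Conditions: 5 (3 equiv), LiN(iPr)2 (6 equiv, commercial solution), THF, 0 °C; add 4, −78 → 0 °C; dilute HCl
Reagents that add atoms: methyl acetoacetate (second molecule of 5), COC(=O)CC(C)=O
Why: Huckin–Weiler γ-alkylation, in which the terminal carbon of the acetoacetate dianion is the most nucleophilic site and two molecules of it should displace the two activated benzylic chlorides at low temperature faster than they deprotonate the flanked, twisted ring C ketone, the excess of dianion keeping one acetoacetate from being alkylated twice.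

Step 4
Reactants: 7 Meldrum's acid (2,2-dimethyl-1,3-dioxane-4,6-dione); 2 butyryl chloride
Product: 8 5-(1-hydroxybutylidene)-2,2-dimethyl-1,3-dioxane-4,6-dione
Conditions: pyridine (2 equiv), CH2Cl2, 0 °C → rt; wash with dilute HCl
Reagents that add atoms: none
Why: Yonemitsu C-acylation of the acidic Meldrum's acid methylene by the acid chloride under pyridine gives the enolised acyl derivative, a standard β-keto acid equivalent.

Step 5
Reactants: 8 5-(1-hydroxybutylidene)-2,2-dimethyl-1,3-dioxane-4,6-dione
Product: 10 N-methoxy-N-methyl-3-oxohexanamide, via butanoylketene 9 (not isolated)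
Conditions: MeNH(OMe)·HCl (1.2 equiv), Et3N (1.2 equiv), toluene, 90 °C
Reagents that add atoms: N,O-dimethylhydroxylamine hydrochloride, CNOC.Cl
Why: On heating, the acyl Meldrum's acid should lose acetone and CO2 to give the acylketene 9, which the amine freed by Et3N traps at the ketene carbon to give the β-keto N-methoxy-N-methylamide (thermolysis–aminolysis of acyl Meldrum's acids).

Step 6
Reactants: 6 dimethyl 5,5'-(5-butanoyl-2,4,6-trimethoxy-1,3-phenylene)bis(3-oxopentanoate); 10 N-methoxy-N-methyl-3-oxohexanamide (2 equiv)
Product: 12 1-[3,5-bis(3-butanoyl-2,4,6-trihydroxybenzyl)-2,4,6-trimethoxyphenyl]butan-1-one, via bis(triketo ester) 11 (not isolated)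
Conditions: 10 (3 equiv), LiN(iPr)2 (3 equiv), THF, −78 °C (Li enolate of 10); added to 6, LiN(iPr)2 (5.2 equiv), THF, 0 then −78 °C; −78 → 0 °C; dilute HCl; crude 11, Mg(OMe)2 (8 equiv), MeOH, reflux; dilute HCl
Reagents that add atoms: N-methoxy-N-methyl-3-oxohexanamide (second molecule of 10), CCCC(=O)CC(=O)N(C)OC
Why: Excess base should turn 6 into its bis(α,γ-dianion), the ring C ketone being parked as a hindered enolate, and each γ-carbon (the CH2 next to the benzylic CH2) adds to the amide carbonyl of one molecule of the lithium enolate of 10, so that two molecules of 10 are consumed per molecule of 6 and the N-methoxy chelates hold the tetrahedral adducts until the acid quench releases the bis(triketo ester) 11 and two molecules of N,O-dimethylhydroxylamine. Mg(OMe)2 then chelates each 3,5,7-trioxo ester chain and C6 of the chain attacks the ester carbonyl in a 6-exo-trig Claisen (Dieckmann-type) closure; loss of methanol and enolisation give the benzene rings B and D, each ring being closed in this same mode, with four ring carbons from the acetoacetate arm and two (C1 and C2) from 10, whose C3 to C6 become the butyryl group. The closest known reaction type is the acylation of β-keto ester dianions by β-keto N-methoxy-N-methylamide enolates followed by magnesium-templated Claisen cyclisation of the triketo esters to acylphloroglucinols, here run in two directions on one core. No stereocentre is formed, since the labile methine carbons of 11 become aromatic carbons. The step needs γ-C-acylation instead of α- or O-acylation, attack at the amide and not at a ketone, and Claisen instead of aldol or pyrone closure. These are secured by the dianion terminus being the only strongly nucleophilic carbon, by the enolate form of 10 masking its ketone, and by magnesium chelation of the triketo ester, while the single γ-position of each arm fixes the regiochemistry.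

Step 7
Reactants: 12 1-[3,5-bis(3-butanoyl-2,4,6-trihydroxybenzyl)-2,4,6-trimethoxyphenyl]butan-1-one
Product: 13 1-[3,5-bis(3-butanoyl-2,4,6-trihydroxybenzyl)-2,4,6-trihydroxyphenyl]butan-1-one
Conditions: BBr3 (12 equiv), CH2Cl2, −78 °C → rt; ice–water; handled under argon
Reagents that add atoms: none
Why: BBr3 ether cleavage (coordination to the ether oxygen, then bromide attack on methyl) should remove all three ring C methyl ethers, two assisted by chelation to the ortho ketone and the third forced by the excess of reagent, while the ketones, the transiently borylated phenols and the diarylmethane links are expected to survive at low temperature.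

Step 8
Reactants: 14 phloroglucinol; 2 butyryl chloride
Product: 15 1-(2,4,6-trihydroxyphenyl)butan-1-one
Conditions: AlCl3 (3.5 equiv), nitrobenzene–CH2Cl2, 0 → 45 °C; ice, dilute HCl
Reagents that add atoms: none
Why: Friedel–Crafts acylation of phloroglucinol should stop at the monoketone because the aluminium-chelated acylphloroglucinol is deactivated towards a second acylation.

Step 9
Reactants: 15 1-(2,4,6-trihydroxyphenyl)butan-1-one
Product: 16 butyrylfilicinic acid (2-butanoyl-3,5-dihydroxy-4,4-dimethylcyclohexa-2,5-dien-1-one)
Conditions: NaOMe (3.5 equiv), MeI (2.5 equiv), MeOH, 0 °C → rt; dilute HCl; chromatography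
Reagents that add atoms: iodomethane, CI
Why: Base-mediated C-methylation of the acylphloroglucinol anion with dearomatisation, in which the second methyl group enters the carbon that already carries the first, should give the gem-dimethyl trione (the usual preparation of acylfilicinic acids), to be separated from under- and over-methylated congeners.

Step 10
Reactants: 16 butyrylfilicinic acid
Product: 17 2-butanoyl-6-[(dimethylamino)methyl]-3,5-dihydroxy-4,4-dimethylcyclohexa-2,5-dien-1-one
Conditions: CH2(NMe2)2 (1.3 equiv), CH2Cl2, 0 °C → rt; evaporate, use promptly
Reagents that add atoms: bis(dimethylamino)methane, CN(C)CN(C)C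
Why: Mannich aminomethylation, in which the acidic vinylogous acid protonates the aminal to the N,N-dimethylmethyleneiminium ion that is captured by the only unsubstituted ring carbon, the excess of aminal and the low temperature keeping the Mannich base from being consumed by unreacted 16.

Step 11
Reactants: 13 1-[3,5-bis(3-butanoyl-2,4,6-trihydroxybenzyl)-2,4,6-trihydroxyphenyl]butan-1-one; 17 2-butanoyl-6-[(dimethylamino)methyl]-3,5-dihydroxy-4,4-dimethylcyclohexa-2,5-dien-1-one (2 equiv)
Product: 19 CNP0188003.0 (pentamer A–B–C–D–E), via quinone methide 18 (not isolated)
Conditions: 17 (2 equiv), added in two portions, 1,4-dioxane, 90 °C, argon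
Reagents that add atoms: Mannich base of butyrylfilicinic acid (second molecule of 17), CCCC(=O)C1=C(O)C(C)(C)C(O)=C(CN(C)C)C1=O
Why: On heating, each of the two molecules of the Mannich base should lose dimethylamine to the quinone methide 18, and the single unsubstituted, doubly ortho-hydroxylated carbon of each of rings B and D adds to its exocyclic methylene (elimination–addition C-alkylation by a Mannich base), so that one molecule of 13 takes up two molecules of 17, ring C having no free position.

**Compound list**

1 | 1,3,5-trimethoxybenzene | COc1cc(OC)cc(OC)c1 | starting material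
2 | butyryl chloride | CCCC(=O)Cl | starting material
3 | 1-(2,4,6-trimethoxyphenyl)butan-1-one | CCCC(=O)c1c(OC)cc(OC)cc1OC | intermediate
4 | 1-[3,5-bis(chloromethyl)-2,4,6-trimethoxyphenyl]butan-1-one | CCCC(=O)c1c(OC)c(CCl)c(OC)c(CCl)c1OC | intermediate
5 | methyl acetoacetate | COC(=O)CC(C)=O | starting material
6 | dimethyl 5,5'-(5-butanoyl-2,4,6-trimethoxy-1,3-phenylene)bis(3-oxopentanoate) | CCCC(=O)c1c(OC)c(CCC(=O)CC(=O)OC)c(OC)c(CCC(=O)CC(=O)OC)c1OC | intermediate
7 | Meldrum's acid (2,2-dimethyl-1,3-dioxane-4,6-dione) | CC1(C)OC(=O)CC(=O)O1 | starting material
8 | 5-(1-hydroxybutylidene)-2,2-dimethyl-1,3-dioxane-4,6-dione | CCCC(O)=C1C(=O)OC(C)(C)OC1=O | intermediate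
9 | butanoylketene (hex-1-ene-1,3-dione), formed and consumed in step 5 | CCCC(=O)C=C=O | intermediate
10 | N-methoxy-N-methyl-3-oxohexanamide | CCCC(=O)CC(=O)N(C)OC | intermediate
11 | dimethyl 4,4'-[(5-butanoyl-2,4,6-trimethoxy-1,3-phenylene)bis(methylene)]bis(3,5,7-trioxodecanoate), keto–enol mixture with configurationally labile methine carbons, carried on crude | CCCC(=O)c1c(OC)c(CC(C(=O)CC(=O)CCC)C(=O)CC(=O)OC)c(OC)c(CC(C(=O)CC(=O)CCC)C(=O)CC(=O)OC)c1OC | intermediate
12 | 1-[3,5-bis(3-butanoyl-2,4,6-trihydroxybenzyl)-2,4,6-trimethoxyphenyl]butan-1-one (trimer B–C–D, ring C as trimethyl ether) | CCCC(=O)c1c(O)cc(O)c(Cc2c(OC)c(Cc3c(O)cc(O)c(C(=O)CCC)c3O)c(OC)c(C(=O)CCC)c2OC)c1O | intermediate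
13 | 1-[3,5-bis(3-butanoyl-2,4,6-trihydroxybenzyl)-2,4,6-trihydroxyphenyl]butan-1-one (trimer B–C–D, all phenols free) | CCCC(=O)c1c(O)cc(O)c(Cc2c(O)c(Cc3c(O)cc(O)c(C(=O)CCC)c3O)c(O)c(C(=O)CCC)c2O)c1O | intermediate
14 | phloroglucinol | Oc1cc(O)cc(O)c1 | starting material
15 | 1-(2,4,6-trihydroxyphenyl)butan-1-one | CCCC(=O)c1c(O)cc(O)cc1O | intermediate
16 | butyrylfilicinic acid (2-butanoyl-3,5-dihydroxy-4,4-dimethylcyclohexa-2,5-dien-1-one) | CCCC(=O)C1=C(O)C(C)(C)C(O)=CC1=O | intermediate
17 | 2-butanoyl-6-[(dimethylamino)methyl]-3,5-dihydroxy-4,4-dimethylcyclohexa-2,5-dien-1-one | CCCC(=O)C1=C(O)C(C)(C)C(O)=C(CN(C)C)C1=O | intermediate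
18 | 2-butanoyl-3-hydroxy-4,4-dimethyl-6-methylidenecyclohex-2-ene-1,5-dione (quinone methide), formed and consumed in step 11 | CCCC(=O)C1=C(O)C(C)(C)C(=O)C(=C)C1=O | intermediate
19 | CNP0188003.0: central 2,4,6-trihydroxybutyrophenone ring C joined through CH2 at both free carbons to rings B and D (each a fully substituted 2,4,6-trihydroxybutyrophenone), which are joined through CH2 to the butyrylfilicinic acid rings A and E | CCCC(=O)C1=C(O)C(C)(C)C(O)=C(Cc2c(O)c(Cc3c(O)c(Cc4c(O)c(CC5=C(O)C(C)(C)C(O)=C(C(=O)CCC)C5=O)c(O)c(C(=O)CCC)c4O)c(O)c(C(=O)CCC)c3O)c(O)c(C(=O)CCC)c2O)C1=O | target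

**Count**

Total steps: 11. Longest linear sequence: 6 steps (steps 1, 2, 3, 6, 7, 11).

**Steps most likely to fail**

Step 6. The pentalithiated species may form incompletely or precipitate. Proton transfer may win over C-acylation at the hindered γ-carbon. Pyrone or aldol closure may compete with the Claisen closure on one arm, leaving half-annulated material. The fallback gives up the annulation and brings in rings B and D as preformed units. It sets out from 4 and 15 and comes back to the route at 12. Compound 15 (about 6 equiv) is C-benzylated by the bis(benzylic chloride) 4 with ZnCl2 (cat.) in 1,4-dioxane at rt to 50 °C, a Friedel–Crafts-type alkylation of a phloroglucinol by an electron-rich benzylic halide. The excess of 15 suppresses double alkylation of one phloroglucinol ring and is recovered. This path makes no new compound (F0).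

Step 11. The Mannich base may revert to 16, which then captures 18 and gives the symmetrical methylene-bis dimer. The second coupling may stall. The amine set free may fragment and re-form the methylene bridges, scrambling the sequence of rings. The fallback inverts the polarity of the coupling. It sets out from 13 and comes back to the route at 19. Compound 13 is aminomethylated at the free carbons of rings B and D with CH2(NMe2)2 (2.2 equiv, CH2Cl2, 0 °C) to give the bis-Mannich base of the trimer F1. Heating F1 with an excess of 16 in 1,4-dioxane eliminates dimethylamine on rings B and D, and the resulting ortho-quinone methides are captured by the free ring carbon of 16.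

Step 3. The dianion may deprotonate the ring C ketone or the first-formed product instead of displacing chloride. The benzylic chlorides may then be used up by enolate alkylation and oligomerisation, or the reaction may stop after one arm. The fallback replaces the strongly basic dianion by a malonate and builds the β-keto ester afterwards. It sets out from 4 and comes back to the route at 6. Alkylation of dimethyl malonate (6 equiv, NaH, THF) by 4 gives the tetramethyl bis-malonate F2. Hydrolysis with LiOH, acidification and heating (decarboxylation) give the bis(propanoic acid) F3. Activation with 1,1'-carbonyldiimidazole gives the bis(acyl imidazole) F4, which is treated in the same flask with Mg(O2CCH2CO2Me)2 in THF (Masamune–Brooks homologation) to give 6.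

**Further compounds**

F0 | step 6 | none | none
F1 | step 11 | 1-{3,5-bis[3-butanoyl-5-[(dimethylamino)methyl]-2,4,6-trihydroxybenzyl]-2,4,6-trihydroxyphenyl}butan-1-one | CCCC(=O)c1c(O)c(CN(C)C)c(O)c(Cc2c(O)c(Cc3c(O)c(CN(C)C)c(O)c(C(=O)CCC)c3O)c(O)c(C(=O)CCC)c2O)c1O
F2 | step 3 | tetramethyl 2,2'-[(5-butanoyl-2,4,6-trimethoxy-1,3-phenylene)bis(methylene)]dimalonate | CCCC(=O)c1c(OC)c(CC(C(=O)OC)C(=O)OC)c(OC)c(CC(C(=O)OC)C(=O)OC)c1OC
F3 | step 3 | 3,3'-(5-butanoyl-2,4,6-trimethoxy-1,3-phenylene)dipropanoic acid | CCCC(=O)c1c(OC)c(CCC(=O)O)c(OC)c(CCC(=O)O)c1OC
F4 | step 3 | 1-[3,5-bis(3-imidazol-1-yl-3-oxopropyl)-2,4,6-trimethoxyphenyl]butan-1-one | CCCC(=O)c1c(OC)c(CCC(=O)n2ccnc2)c(OC)c(CCC(=O)n2ccnc2)c1OC
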